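**Assumptions (one line):** The SMILES is read as the cis-fused decalin (5R,8S,9R,10S), i.e. the 5-epi-ilimaquinone skeleton, named (1R,2S,4aR,8aS) as a naphthalene; terpenoid numbering C1–C10 is used below (C4 bears =CH2, C5/C10 are the ring-fusion carbons, C8 is CHMe, C9 is the quaternary carbon bearing the CH2-quinone). The catalyst antipode in Step 2 is whichever delivers (1S,6S)-5; the (R)-prolinol-derived catalyst is assumed.

**Retrosynthetic overview**
1. Hydroxy-methoxy-quinone ⇐ 2,3,5,6-tetramethoxyaryl group (CAN oxidation, then selective hydrolysis), done last.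
2. C6 oxygen removed by Wolff–Kishner; C8 ⇐ dissolving-metal reduction of a C7=C8(Me) enone, with H delivered to the α face.
3. Ring A (formed last), the C5 quaternary centre, the cis ring fusion and the C4 exo-methylene ⇐ one gold(I)-catalysed 6-exo-dig silyl enol ether/alkyne (Conia-ene-type) cyclisation.
4. C10 ⇐ cuprate addition of a pentynyl chain to a chiral 4,4-disubstituted cyclohexa-2,5-dienone, anti to the arylmethyl group, with the enolate trapped as the silyl dienol ether.
5. Ring B (formed first) and C9 ⇐ catalytic enantioselective Diels–Alder of tiglaldehyde with a 2-silyloxy diene; aryl group by ArLi addition and deoxygenation. No enolate benzylation and no Wittig methylenation are used.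

**Route**

Step 1
Reactants: 1, 3-methylbut-3-en-2-one; 2, triisopropylsilyl triflate
Product: 3, 3-methyl-2-[(triisopropylsilyl)oxy]buta-1,3-diene
Conditions: TIPSOTf, Et3N, Et2O, 0 °C → rt
Reagents that add atoms: triisopropylsilyl triflate (2), CC(C)[Si](C(C)C)(C(C)C)OS(=O)(=O)C(F)(F)F
Why: Soft enolisation/O-silylation of an enone whose only enolisable position is the acetyl CH3 gives the 2-silyloxy diene as a single regioisomer.

Step 2
Reactants: 3, the silyloxy diene; 4, (E)-2-methylbut-2-enal (tiglaldehyde)
Product: 5, (1S,6S)-1,3,6-trimethyl-4-[(triisopropylsilyl)oxy]cyclohex-3-ene-1-carbaldehyde (1,6-dimethyl cis)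
Conditions: (R)-o-tolyl-CBS oxazaborolidine (20 mol %), Tf2NH (18 mol %), CH2Cl2, −78 → −40 °C
Reagents that add atoms: (E)-2-methylbut-2-enal (4), C/C=C(\C)C=O
Why: Catalytic enantioselective Diels–Alder with a chiral oxazaborolidinium Lewis acid, which is known to work with α-substituted enals; the 2-silyloxy group enforces "para" regiochemistry (CHO carbon 1,4 to C–OSi), the diene adds to the Si face of the enal α-carbon to set the quaternary centre (future C9), and the cis-dimethyl relationship follows from the (E)-dienophile.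

Step 3
Reactants: 5; 6, 1,2,4,5-tetramethoxybenzene; 7, acetic anhydride
Product: 8, [(1S,6S)-1,3,6-trimethyl-4-[(triisopropylsilyl)oxy]cyclohex-3-en-1-yl](2,3,5,6-tetramethoxyphenyl)methyl acetate (mixture at the carbinol carbon)
Conditions: 6, n-BuLi, THF, 0 °C → rt; then 5, −78 °C; then Ac2O, −78 → 0 °C
Reagents that add atoms: 1,2,4,5-tetramethoxybenzene (6), COc1cc(OC)c(OC)cc1OC; acetic anhydride (7), CC(=O)OC(C)=O
Why: Directed ortho-lithiation between two methoxy groups and 1,2-addition of the aryllithium to the non-enolisable neopentyl aldehyde, with the alkoxide trapped as acetate; the new carbinol centre is removed in the next step and the silyl enol ether is inert.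

Step 4
Reactants: 8
Product: 9, (4R,5S)-2,4,5-trimethyl-4-[(2,3,5,6-tetramethoxyphenyl)methyl]cyclohexan-1-one (C2 epimers)
Conditions: Li, NH3(l)/THF, −78 °C; NH4Cl; then TBAF, AcOH, THF, 0 °C
Reagents that add atoms: none
Why: Dissolving-metal hydrogenolysis of the benzylic C–O bond (Birch-type benzylic deoxygenation) avoids a benzylic cation next to the quaternary carbon, and fluoride then unmasks the ketone; the C2 configuration is irrelevant because it becomes sp2.

Step 5
Reactants: 9
Product: 10, (4S)-2,4,5-trimethyl-4-[(2,3,5,6-tetramethoxyphenyl)methyl]cyclohexa-2,5-dien-1-one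
Conditions: IBX (3.5 equiv), 4-methoxypyridine N-oxide (3.5 equiv), DMSO, 25 → 45 °C
Reagents that add atoms: none
Why: IBX-mediated α,β-dehydrogenation on both sides of the ketone gives the cross-conjugated dienone (the quaternary C4 blocks aromatisation); this removes the old C5 stereocentre deliberately so that C9 is the only stereocentre, and the N-oxide-ligated reagent at low temperature is chosen to spare the electron-rich arene.

Step 6
Reactants: 10; 11, (5-chloropent-1-yn-1-yl)trimethylsilane; 2, triisopropylsilyl triflate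
Product: 12, triisopropyl({(5S,6S)-1,4,5-trimethyl-5-[(2,3,5,6-tetramethoxyphenyl)methyl]-6-[5-(trimethylsilyl)pent-4-yn-1-yl]cyclohexa-1,3-dien-2-yl}oxy)silane (chain cis to the C5 methyl, trans to the arylmethyl)
Conditions: 11, Mg, THF, reflux (→ RMgCl); CuBr·SMe2 (0.5 equiv), THF, −78 °C; 10, −78 → −40 °C; then TIPSOTf, Et3N, −78 → 0 °C
Reagents that add atoms: (5-chloropent-1-yn-1-yl)trimethylsilane (11), C[Si](C)(C)C#CCCCCl; triisopropylsilyl triflate (2), CC(C)[Si](C(C)C)(C(C)C)OS(=O)(=O)C(F)(F)F
Why: Organocuprate 1,4-addition with enolate O-silylation; the cuprate attacks the unsubstituted β-carbon of the 2-methyl enone arm (the other arm is β-methyl and neopentyl) on the face anti to the bulky tetramethoxybenzyl group, setting C10 with the chain cis to the C9 methyl, and the enolate is fixed regiospecifically as the C5=C6 silyl enol ether.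

Step 7
Reactants: 12
Product: 13, triisopropyl({(5S,6S)-1,4,5-trimethyl-6-(pent-4-yn-1-yl)-5-[(2,3,5,6-tetramethoxyphenyl)methyl]cyclohexa-1,3-dien-2-yl}oxy)silane
Conditions: K2CO3, MeOH/THF, 0 °C → rt
Reagents that add atoms: none
Why: Mild methanolysis removes the alkynyl TMS group selectively, while the hindered TIPS dienol ether is stable to carbonate.

Step 8
Reactants: 13
Product: 14, (4S,4aS,8aR)-3,4,8a-trimethyl-8-methylidene-4-[(2,3,5,6-tetramethoxyphenyl)methyl]-4a,5,6,7,8,8a-hexahydronaphthalen-1(4H)-one (cis-fused)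
Conditions: Ph3PAuCl (10 mol %), AgBF4 (10 mol %), CH2Cl2/MeOH 10:1, 40 °C
Reagents that add atoms: none
Why: Gold(I)-catalysed 6-exo-dig carbocyclisation of a silyl enol ether onto a terminal alkyne (Conia-ene type) forms the C4–C5 bond, the C5 quaternary centre and the exo-methylene in one step after protodeauration; the three-carbon tether on C10 can only reach the same face of C5, so the cis ring fusion (C5-Me and H10 cis) is enforced.

Step 9
Reactants: 14
Product: 15, (3S,4R,4aS,8aR)-3,4,8a-trimethyl-8-methylidene-4-[(2,3,5,6-tetramethoxyphenyl)methyl]octahydronaphthalen-1(2H)-one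
Conditions: Li, NH3(l)/THF, t-BuOH (1 equiv), −78 °C, 15 min; NH4Cl
Reagents that add atoms: none
Why: Dissolving-metal enone reduction protonates the β-carbon (C8) axially from the α face, anti to the axial C9 methyl and ring A, giving the equatorial β-methyl (C8-Me cis to C9-Me); the isolated exo-methylene is not reduced.

Step 10
Reactants: 15
Product: 16, 3-{[(1R,2S,4aR,8aS)-1,2,4a-trimethyl-5-methylidenedecahydronaphthalen-1-yl]methyl}-1,2,4,5-tetramethoxybenzene
Conditions: N2H4·H2O, KOH, diethylene glycol, 130 → 200 °C, under Ar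
Reagents that add atoms: none
Why: Wolff–Kishner (Huang-Minlon) deoxygenation of the C6 ketone; the α-carbon C5 is quaternary so the β,γ-alkene cannot move into conjugation, no stereocentre is epimerisable, and oxygen is excluded to prevent diimide reduction of the alkene.

Step 11
Reactants: 16
Product: 17, 2,5-dimethoxy-3-{[(1R,2S,4aR,8aS)-1,2,4a-trimethyl-5-methylidenedecahydronaphthalen-1-yl]methyl}cyclohexa-2,5-diene-1,4-dione
Conditions: CAN (2.5 equiv), MeCN/H2O 3:1, 0 °C
Reagents that add atoms: water, O (source of the two carbonyl oxygens)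
Why: Ceric ammonium nitrate oxidative demethylation of a para-dimethoxy pair gives the p-quinone; both possible para pairs lead to the same 3-alkyl-2,5-dimethoxyquinone by symmetry, and the exo-methylene tolerates CAN at 0 °C.

Step 12
Reactants: 17
Product: 18, 2-hydroxy-5-methoxy-3-{[(1R,2S,4aR,8aS)-1,2,4a-trimethyl-5-methylidenedecahydronaphthalen-1-yl]methyl}cyclohexa-2,5-diene-1,4-dione (target, CID21727418)
Conditions: 2 M aq. KOH, MeOH, rt; then 1 M HCl
Reagents that add atoms: potassium hydroxide/water, [OH-].[K+] / O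
Why: Addition–elimination saponification of one vinylogous ester; the methoxy group next to the alkyl substituent is twisted out of conjugation and expected to be the more electrophilic, and the resulting hydroxyquinone anion deactivates the ring so hydrolysis stops at the mono-hydroxy stage.

**Compound list**
1 | 3-methylbut-3-en-2-one | CC(=O)C(C)=C | starting material
2 | triisopropylsilyl triflate | CC(C)[Si](C(C)C)(C(C)C)OS(=O)(=O)C(F)(F)F | starting material
3 | 3-methyl-2-[(triisopropylsilyl)oxy]buta-1,3-diene | C=C(C)C(=C)O[Si](C(C)C)(C(C)C)C(C)C | intermediate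
4 | (E)-2-methylbut-2-enal | C/C=C(\C)C=O | starting material
5 | (1S,6S)-1,3,6-trimethyl-4-[(triisopropylsilyl)oxy]cyclohex-3-ene-1-carbaldehyde | CC1=C(O[Si](C(C)C)(C(C)C)C(C)C)C[C@H](C)[C@@](C)(C=O)C1 | intermediate
6 | 1,2,4,5-tetramethoxybenzene | COc1cc(OC)c(OC)cc1OC | starting material
7 | acetic anhydride | CC(=O)OC(C)=O | starting material
8 | [(1S,6S)-1,3,6-trimethyl-4-[(triisopropylsilyl)oxy]cyclohex-3-en-1-yl](2,3,5,6-tetramethoxyphenyl)methyl acetate | CC1=C(O[Si](C(C)C)(C(C)C)C(C)C)C[C@H](C)[C@@](C)(C(OC(C)=O)c2c(OC)c(OC)cc(OC)c2OC)C1 | intermediate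
9 | (4R,5S)-2,4,5-trimethyl-4-[(2,3,5,6-tetramethoxyphenyl)methyl]cyclohexan-1-one | CC1C(=O)C[C@H](C)[C@@](C)(Cc2c(OC)c(OC)cc(OC)c2OC)C1 | intermediate
10 | (4S)-2,4,5-trimethyl-4-[(2,3,5,6-tetramethoxyphenyl)methyl]cyclohexa-2,5-dien-1-one | CC1=C[C@](C)(Cc2c(OC)c(OC)cc(OC)c2OC)C(C)=CC1=O | intermediate
11 | (5-chloropent-1-yn-1-yl)trimethylsilane | C[Si](C)(C)C#CCCCCl | starting material
12 | TIPS dienol ether with TMS-alkyne chain, (5S,6S) | CC1=C(O[Si](C(C)C)(C(C)C)C(C)C)C=C(C)[C@@](C)(Cc2c(OC)c(OC)cc(OC)c2OC)[C@@H]1CCCC#C[Si](C)(C)C | intermediate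
13 | TIPS dienol ether with terminal alkyne, (5S,6S) | CC1=C(O[Si](C(C)C)(C(C)C)C(C)C)C=C(C)[C@@](C)(Cc2c(OC)c(OC)cc(OC)c2OC)[C@@H]1CCCC#C | intermediate
14 | (4S,4aS,8aR)-3,4,8a-trimethyl-8-methylidene-4-[(2,3,5,6-tetramethoxyphenyl)methyl]-4a,5,6,7,8,8a-hexahydronaphthalen-1(4H)-one | C=C1CCC[C@H]2[C@](C)(Cc3c(OC)c(OC)cc(OC)c3OC)C(C)=CC(=O)[C@@]12C | intermediate
15 | (3S,4R,4aS,8aR)-3,4,8a-trimethyl-8-methylidene-4-[(2,3,5,6-tetramethoxyphenyl)methyl]octahydronaphthalen-1(2H)-one | C=C1CCC[C@H]2[C@](C)(Cc3c(OC)c(OC)cc(OC)c3OC)[C@@H](C)CC(=O)[C@@]12C | intermediate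
16 | 3-{[(1R,2S,4aR,8aS)-1,2,4a-trimethyl-5-methylidenedecahydronaphthalen-1-yl]methyl}-1,2,4,5-tetramethoxybenzene | C=C1CCC[C@H]2[C@](C)(Cc3c(OC)c(OC)cc(OC)c3OC)[C@@H](C)CC[C@@]12C | intermediate
17 | 2,5-dimethoxy-3-{[(1R,2S,4aR,8aS)-1,2,4a-trimethyl-5-methylidenedecahydronaphthalen-1-yl]methyl}cyclohexa-2,5-diene-1,4-dione | C=C1CCC[C@H]2[C@](C)(CC3=C(OC)C(=O)C=C(OC)C3=O)[C@@H](C)CC[C@@]12C | intermediate
18 | 2-hydroxy-5-methoxy-3-{[(1R,2S,4aR,8aS)-1,2,4a-trimethyl-5-methylidenedecahydronaphthalen-1-yl]methyl}cyclohexa-2,5-diene-1,4-dione | C=C1CCC[C@H]2[C@](C)(CC3=C(O)C(=O)C=C(OC)C3=O)[C@@H](C)CC[C@@]12C | target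

**Totals**
Total steps: 12. Longest linear sequence: 12 (1 → 18); compounds 2, 4, 6, 7 and 11 are purchased.

**Three steps most likely to fail, with fallbacks**
- **Step 6** (facial selectivity of the cuprate addition rests only on Me versus CH2Ar at C9; the benzyl dienone may also fragment under electron transfer). Fallback: put the chain on the Diels–Alder diene instead, using (E)-3-methyl-2-silyloxy-nona-1,3-dien-8-yne (alkyne protected). The C10 configuration from the cycloaddition is then erased by Saegusa oxidation to the C5=C10 enone and reset by conjugate reduction, which delivers H to the α face anti to the axial C9 methyl; the enolate is trapped for the same gold cyclisation. This needs no dienone and keeps the C8 centre from the Diels–Alder.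
- **Step 5** (double dehydrogenation next to a very electron-rich arene; the product is acid-labile). Fallback: change the diene in Step 2 to a 2-methyl-1-amino-3-siloxy (Rawal-type) diene so the C5=C10 enone arises by β-elimination after cycloaddition. Only one Pd(II) Saegusa oxidation, via the kinetic silyl dienol ether, is then needed for C7=C8.
- **Step 8** (6-exo-dig closure onto a tetrasubstituted enol ether carbon; protodesilylation may compete). Fallback: use a 4-bromopent-4-enyl zinc–copper reagent in Step 6 and close ring A by Pd(0)-catalysed intramolecular α-alkenylation of the enolate/silyl enol ether with the vinyl bromide. This gives the same cis-fused exo-methylene decalone without an alkyne or gold.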